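**Plan**

- Cuts, in retrosynthetic order: the acetate (C10–O) and anisoate (C6–O) ester bonds; the C6 carbinol back to a ketone masked as a 1,3-dithiane; the C5–C6 bond of ring B (cycloheptene); the C9–C10 bond; the C1–C5 bond of ring A (cyclopentane); the C2–C3 bond.
- Enabling feature: on ring A the tertiary C4 hydroxyl and the C5–C6 bond are trans. This is the outcome of anti opening of a C4–C5 epoxide at C5 by a C6 carbanion that is tethered to C1 through C10 and the Z C8=C9 alkene.
- Forward order: C2–C3 by hydrazone alkylation; ring A by alkylidene carbene 1,5 C–H insertion (C4=C5 cyclopentene, quaternary C1); epoxidation; chain joined at C9–C10 by Nozaki–Hiyama–Kishi coupling with a Z vinyl iodide carrying the dithiane; ring B by dithiane-anion epoxide opening; then unmasking, reduction and two acylations.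
- Stereochemistry: C1 from (R)-3-bromo-2-methylpropan-1-ol (retention in the C–H insertion); C4 and C5 from epoxidation anti to the CH2OSi group, then inversion at C5; C10 from Felkin–Anh addition to the aldehyde on C1; C6 from hydride addition to the convex face of the cis-fused bicycle.

Key step: step 13

Remark: positions are numbered as in daucane (C1 ring-fusion carbon with CH3, C2, C3, C4 isopropyl carbinol, C5 ring-fusion CH, C6 to C10 around ring B with C8=C9); because the halide carbon of the C3 building block becomes C2 and its oxygenated carbon becomes C10, the target requires the (R) series, so the catalogue compound (R)-3-bromo-2-methylpropan-1-ol is used.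

**Step 1**
Reactants: 1 (R)-3-bromo-2-methylpropan-1-ol
Product: 2 (R)-(3-bromo-2-methylpropoxy)(tert-butyl)diphenylsilane
Conditions: TBDPSCl, imidazole, DMF, rt
Reagents that add atoms: tert-butyl(chloro)diphenylsilane, CC(C)(C)[Si](Cl)(c1ccccc1)c1ccccc1
Why: Imidazole-promoted silylation of a primary alcohol (silyl ether formation) leaves the bromide and the stereocentre untouched, and the bulky silyl group is chosen because it later shields one face of ring A.

**Step 2**
Reactants: 3 3-methylbutan-2-one
Product: 4 (E)-3-methylbutan-2-one N,N-dimethylhydrazone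
Conditions: Me2NNH2, AcOH (cat.), EtOH, reflux
Reagents that add atoms: N,N-dimethylhydrazine, CN(C)N
Why: Hydrazone formation from a ketone provides an azaenolate precursor that can be monoalkylated cleanly on the methyl side, which a simple ketone enolate would not do reliably with a β-branched halide.

**Step 3**
Reactants: 4 (E)-3-methylbutan-2-one N,N-dimethylhydrazone; 2 (R)-(3-bromo-2-methylpropoxy)(tert-butyl)diphenylsilane
Product: 7 (S)-7-[(tert-butyldiphenylsilyl)oxy]-2,6-dimethylheptan-3-one, via lithium azaenolate 5 (not isolated), via alkylated hydrazone 6 (not isolated)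
Conditions: LDA, THF, 0 °C; then 2, −78 °C → rt; then aq. oxalic acid, Et2O, rt
Reagents that add atoms: water, O
Why: Hydrazone azaenolate alkylation (Corey–Enders type) in which LDA removes a proton from the less substituted α-carbon, the azaenolate displaces the primary bromide by SN2 to form C2–C3, and two-phase oxalic acid hydrolysis returns the ketone without loss of the silyl ether; the stereocentre is not involved and changes descriptor only because the priorities change.

**Step 4**
Reactants: 7 (S)-7-[(tert-butyldiphenylsilyl)oxy]-2,6-dimethylheptan-3-one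
Product: 10 tert-butyl{[(1S)-1-methyl-3-(propan-2-yl)cyclopent-2-en-1-yl]methoxy}diphenylsilane, via diazoalkene 8 (not isolated), via alkylidene carbene 9 (not isolated)
Conditions: Me3SiCHN2, n-BuLi, THF, −78 °C → rt
Reagents that add atoms: (trimethylsilyl)diazomethane, C[Si](C)(C)C=[N+]=[N-]
Why: Alkylidene carbene 1,5 C–H insertion, in which LiC(N2)SiMe3 adds to the ketone, Peterson-type loss of LiOSiMe3 gives the diazoalkene, loss of N2 gives the carbene, and the carbene inserts into the only C–H bond five atoms away (the tertiary C1–H) with retention, so that quaternary C1, the C1–C5 bond and the C4=C5 alkene arise together.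

**Step 5**
Reactants: 10 tert-butyl{[(1S)-1-methyl-3-(propan-2-yl)cyclopent-2-en-1-yl]methoxy}diphenylsilane
Product: 11 tert-butyl{[(1R,2R,5R)-2-methyl-5-(propan-2-yl)-6-oxabicyclo[3.1.0]hexan-2-yl]methoxy}diphenylsilane
Conditions: dimethyldioxirane (acetone solution), CH2Cl2, 0 °C
Reagents that add atoms: dimethyldioxirane, CC1(C)OO1
Why: Electrophilic epoxidation of the trisubstituted C4=C5 alkene under neutral conditions should occur anti to the bulky silyloxymethyl group on the neighbouring quaternary C1, which places the epoxide oxygen cis to the C1 methyl and sets C4 and C5 (the minor face isomer would be removed by chromatography).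

**Step 6**
Reactants: 11 tert-butyl{[(1R,2R,5R)-2-methyl-5-(propan-2-yl)-6-oxabicyclo[3.1.0]hexan-2-yl]methoxy}diphenylsilane
Product: 12 [(1R,2R,5R)-2-methyl-5-(propan-2-yl)-6-oxabicyclo[3.1.0]hexan-2-yl]methanol
Conditions: TBAF, THF, 0 °C → rt
Reagents that add atoms: none
Why: Fluoride-mediated desilylation is compatible with the epoxide because the liberated alkoxide could attack it only through a four-membered transition state at C5 or at the fully substituted C4.

**Step 7**
Reactants: 12 [(1R,2R,5R)-2-methyl-5-(propan-2-yl)-6-oxabicyclo[3.1.0]hexan-2-yl]methanol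
Product: 13 (1R,2S,5R)-2-methyl-5-(propan-2-yl)-6-oxabicyclo[3.1.0]hexane-2-carbaldehyde
Conditions: nPr4NRuO4 (cat.), NMO, 4 Å MS, CH2Cl2, rt
Reagents that add atoms: none
Why: Ley–Griffith oxidation of a primary alcohol proceeds under neutral conditions that spare the acid-sensitive epoxide, and the aldehyde has no α-hydrogen and so cannot epimerise or eliminate.

**Step 8**
Reactants: 14 propargyl alcohol
Product: 16 (2Z)-3-iodo-2-methylprop-2-en-1-ol, via alkenylmagnesium alkoxide 15 (not isolated)
Conditions: MeMgBr, CuI (cat.), THF, −10 °C → rt; then I2, −78 °C → 0 °C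
Reagents that add atoms: methylmagnesium bromide, C[Mg]Br; iodine, II
Why: Copper-catalysed carbomagnesiation of a propargylic alkoxide adds CH3 to the internal carbon and magnesium to the terminal carbon cis to CH2O (anti addition directed by the magnesium alkoxide), and iodinolysis with retention gives the Z vinyl iodide that fixes the C8=C9 geometry.

**Step 9**
Reactants: 16 (2Z)-3-iodo-2-methylprop-2-en-1-ol
Product: 17 (1Z)-3-bromo-1-iodo-2-methylprop-1-ene
Conditions: CBr4, PPh3, CH2Cl2, 0 °C
Reagents that add atoms: tetrabromomethane, BrC(Br)(Br)Br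
Why: Appel bromination converts the primary allylic alcohol into the bromide under neutral conditions without affecting the alkene geometry or the vinyl iodide.

**Step 10**
Reactants: 18 1,3-dithiane; 17 (1Z)-3-bromo-1-iodo-2-methylprop-1-ene
Product: 20 2-[(2Z)-3-iodo-2-methylprop-2-en-1-yl]-1,3-dithiane, via 2-lithio-1,3-dithiane 19 (not isolated)
Conditions: n-BuLi, THF, −30 °C; then 17, −78 °C
Reagents that add atoms: none
Why: Corey–Seebach alkylation, in which the lithiated dithiane displaces the allylic bromide by SN2 much faster than it exchanges with the vinyl iodide at low temperature, installs the masked C6 carbonyl and forms C6–C7.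

**Step 11**
Reactants: 13 (1R,2S,5R)-2-methyl-5-(propan-2-yl)-6-oxabicyclo[3.1.0]hexane-2-carbaldehyde; 20 2-[(2Z)-3-iodo-2-methylprop-2-en-1-yl]-1,3-dithiane
Product: 22 (1S,2Z)-4-(1,3-dithian-2-yl)-3-methyl-1-[(1R,2R,5R)-2-methyl-5-(propan-2-yl)-6-oxabicyclo[3.1.0]hexan-2-yl]but-2-en-1-ol, via alkenylchromium dichloride 21 (not isolated)
Conditions: CrCl2, NiCl2 (cat.), DMSO, rt
Reagents that add atoms: none
Why: Nozaki–Hiyama–Kishi coupling, in which nickel activates the vinyl iodide and the resulting trivalent alkenylchromium species adds chemoselectively to the aldehyde with retention of the Z geometry while tolerating the epoxide and the dithiane; C10 is set by Felkin–Anh addition anti to the C1–C5 bond and past the C1 methyl, which should favour the (10S) alcohol, and the C10 epimer would be separated.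

**Step 12**
Reactants: 22 (1S,2Z)-4-(1,3-dithian-2-yl)-3-methyl-1-[(1R,2R,5R)-2-methyl-5-(propan-2-yl)-6-oxabicyclo[3.1.0]hexan-2-yl]but-2-en-1-ol
Product: 23 tert-butyl{[(1S,2Z)-4-(1,3-dithian-2-yl)-3-methyl-1-[(1R,2S,5R)-2-methyl-5-(propan-2-yl)-6-oxabicyclo[3.1.0]hexan-2-yl]but-2-en-1-yl]oxy}dimethylsilane
Conditions: TBSOTf, 2,6-lutidine, CH2Cl2, −78 °C
Reagents that add atoms: tert-butyldimethylsilyl trifluoromethanesulfonate, CC(C)(C)[Si](C)(C)OS(=O)(=O)C(F)(F)F
Why: Silyl triflate silylation of a hindered secondary alcohol is fast at −78 °C in the presence of the hindered base, so the epoxide should not be opened, and the ether removes the only hydroxyl proton before the metalation.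

**Step 13**
Reactants: 23 tert-butyl{[(1S,2Z)-4-(1,3-dithian-2-yl)-3-methyl-1-[(1R,2S,5R)-2-methyl-5-(propan-2-yl)-6-oxabicyclo[3.1.0]hexan-2-yl]but-2-en-1-yl]oxy}dimethylsilane
Product: 25 (1S,4R,5S,10S)-10-[(tert-butyldimethylsilyl)oxy]-4-hydroxydauc-8-en-6-one propane-1,3-diyl dithioacetal, via lithiated dithiane 24 (not isolated)
Conditions: t-BuLi, HMPA, THF, −78 °C → 0 °C; then H2O
Reagents that add atoms: none
Why: t-BuLi/HMPA removes the dithiane C6–H to give the 2-lithio-1,3-dithiane 24, whose carbanion attacks C5 of the C4–C5 epoxide anti to the C5–O bond in an SN2 opening that forms C5–C6 and releases the tertiary C4 alkoxide; the closest known reaction type is the intramolecular opening of epoxides by lithiated dithianes and sulfone-stabilised carbanions. Ring B closes in a 7-exo-tet mode, the breaking C5–O bond lying outside the new ring. C5 is the only new stereocentre and is set by inversion at the epoxide carbon, so it follows from the epoxide face fixed in step 5, while the oxygen stays on C4 on its original face and therefore ends trans to C6. The step needs attack at C5 and not at the fully substituted C4; this is secured by the substitution pattern and by the tether, since the chain leaves C1 on the face opposite the epoxide oxygen and can reach only the backside of C5, whereas the 8-endo attack at C4 is hindered and out of reach. The Z C8=C9 alkene and the quaternary C1 hold C6 near C5, and metalation at −78 °C without any Lewis acid should suppress base-induced isomerisation of the epoxide to an allylic alcohol and ionisation at C4.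

**Step 14**
Reactants: 25 (1S,4R,5S,10S)-10-[(tert-butyldimethylsilyl)oxy]-4-hydroxydauc-8-en-6-one propane-1,3-diyl dithioacetal
Product: 26 (1S,4R,5S,10S)-10-[(tert-butyldimethylsilyl)oxy]-4-hydroxydauc-8-en-6-one
Conditions: PhI(OCOCF3)2, NaHCO3, MeCN/H2O (9:1), 0 °C
Reagents that add atoms: water, O
Why: Oxidative dithioacetal hydrolysis with a trivalent iodine reagent tolerates the alkene and the silyl ether, and the bicarbonate buffer and short reaction time at 0 °C are meant to keep the tertiary β-hydroxy ketone from dehydrating and the β,γ-alkene from moving into conjugation, the ketone being reduced at once.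

**Step 15**
Reactants: 26 (1S,4R,5S,10S)-10-[(tert-butyldimethylsilyl)oxy]-4-hydroxydauc-8-en-6-one
Product: 27 (1S,4R,5R,6S,10S)-10-[(tert-butyldimethylsilyl)oxy]dauc-8-ene-4,6-diol
Conditions: NaBH4, CeCl3·7H2O, MeOH, −78 °C
Reagents that add atoms: none
Why: Borohydride reduction under Luche conditions is nearly neutral, and hydride should add to the convex face of the cis-fused bicycle (the face of H-5), because the other face of C6 is screened by C4 and its isopropyl group, which is cis to C6 on ring A; this places the C6 oxygen anti to H-5 as the (6S) configuration requires.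

**Step 16**
Reactants: 27 (1S,4R,5R,6S,10S)-10-[(tert-butyldimethylsilyl)oxy]dauc-8-ene-4,6-diol
Product: 28 (1S,4R,5R,6S,10S)-10-[(tert-butyldimethylsilyl)oxy]-4-hydroxydauc-8-en-6-yl 4-methoxybenzoate
Conditions: 4-MeOC6H4COCl, Et3N, DMAP (cat.), CH2Cl2, 0 °C → rt
Reagents that add atoms: 4-methoxybenzoyl chloride, COc1ccc(C(Cl)=O)cc1
Why: DMAP-catalysed acylation with an acid chloride esterifies the secondary C6 alcohol, while the much more hindered tertiary C4 alcohol stays free.

**Step 17**
Reactants: 28 (1S,4R,5R,6S,10S)-10-[(tert-butyldimethylsilyl)oxy]-4-hydroxydauc-8-en-6-yl 4-methoxybenzoate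
Product: 29 (1S,4R,5R,6S,10S)-4,10-dihydroxydauc-8-en-6-yl 4-methoxybenzoate
Conditions: HF·pyridine, pyridine, THF, 0 °C → rt
Reagents that add atoms: none
Why: Buffered fluoride desilylation removes the C10 silyl ether without the ester cleavage or acyl migration that a basic fluoride source could cause.

**Step 18**
Reactants: 29 (1S,4R,5R,6S,10S)-4,10-dihydroxydauc-8-en-6-yl 4-methoxybenzoate
Product: 30 (1S,4R,5R,6S,10S)-10-acetoxy-4-hydroxydauc-8-en-6-yl 4-methoxybenzoate
Conditions: Ac2O, pyridine, DMAP (cat.), CH2Cl2, rt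
Reagents that add atoms: acetic anhydride, CC(=O)OC(C)=O
Why: DMAP-catalysed acetylation esterifies the secondary allylic C10 alcohol, while the tertiary C4 alcohol does not react under these mild conditions, which gives the target.

**Compound list**

1 | (R)-3-bromo-2-methylpropan-1-ol | OC[C@@H](C)CBr | starting material
2 | (R)-(3-bromo-2-methylpropoxy)(tert-butyl)diphenylsilane | CC(C)(C)[Si](c1ccccc1)(c1ccccc1)OC[C@@H](C)CBr | intermediate
3 | 3-methylbutan-2-one | CC(C)C(C)=O | starting material
4 | (E)-3-methylbutan-2-one N,N-dimethylhydrazone | CC(C)/C(C)=N/N(C)C | intermediate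
5 | lithium azaenolate of 4 (N-lithio ene-hydrazine, formed in the flask) | [Li]N(N(C)C)C(=C)C(C)C | intermediate
6 | (S)-7-[(tert-butyldiphenylsilyl)oxy]-2,6-dimethylheptan-3-one N,N-dimethylhydrazone (formed in the flask) | CC(C)C(CC[C@H](C)CO[Si](c1ccccc1)(c1ccccc1)C(C)(C)C)=NN(C)C | intermediate
7 | (S)-7-[(tert-butyldiphenylsilyl)oxy]-2,6-dimethylheptan-3-one | CC(C)C(=O)CC[C@H](C)CO[Si](c1ccccc1)(c1ccccc1)C(C)(C)C | intermediate
8 | tert-butyl{[(2S)-5-(diazomethylidene)-2,6-dimethylheptyl]oxy}diphenylsilane (diazoalkene, formed in the flask) | CC(C)C(CC[C@H](C)CO[Si](c1ccccc1)(c1ccccc1)C(C)(C)C)=C=[N+]=[N-] | intermediate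
9 | alkylidene carbene from 8 by loss of N2 (divalent carbon on the former carbonyl carbon, formed in the flask) | CC(C)C(CC[C@H](C)CO[Si](c1ccccc1)(c1ccccc1)C(C)(C)C)=[C] | intermediate
10 | tert-butyl{[(1S)-1-methyl-3-(propan-2-yl)cyclopent-2-en-1-yl]methoxy}diphenylsilane | CC(C)C1=C[C@@](C)(CO[Si](c2ccccc2)(c2ccccc2)C(C)(C)C)CC1 | intermediate
11 | tert-butyl{[(1R,2R,5R)-2-methyl-5-(propan-2-yl)-6-oxabicyclo[3.1.0]hexan-2-yl]methoxy}diphenylsilane (epoxide oxygen cis to the ring methyl) | CC(C)(C)[Si](c1ccccc1)(c1ccccc1)OC[C@@]2(C)CC[C@]3(C(C)C)O[C@H]23 | intermediate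
12 | [(1R,2R,5R)-2-methyl-5-(propan-2-yl)-6-oxabicyclo[3.1.0]hexan-2-yl]methanol | OC[C@@]1(C)CC[C@]2(C(C)C)O[C@H]12 | intermediate
13 | (1R,2S,5R)-2-methyl-5-(propan-2-yl)-6-oxabicyclo[3.1.0]hexane-2-carbaldehyde | O=C[C@@]1(C)CC[C@]2(C(C)C)O[C@H]12 | intermediate
14 | propargyl alcohol (prop-2-yn-1-ol) | C#CCO | starting material
15 | bromomagnesium (2Z)-3-(bromomagnesio)-2-methylprop-2-en-1-olate (formed in the flask) | Br[Mg]OC/C(C)=C\[Mg]Br | intermediate
16 | (2Z)-3-iodo-2-methylprop-2-en-1-ol | OC/C(C)=C\I | intermediate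
17 | (1Z)-3-bromo-1-iodo-2-methylprop-1-ene | BrC/C(C)=C\I | intermediate
18 | 1,3-dithiane | C1CSCSC1 | starting material
19 | 2-lithio-1,3-dithiane (formed in the flask) | [Li]C1SCCCS1 | intermediate
20 | 2-[(2Z)-3-iodo-2-methylprop-2-en-1-yl]-1,3-dithiane | I/C=C(C)\CC1SCCCS1 | intermediate
21 | [(1Z)-3-(1,3-dithian-2-yl)-2-methylprop-1-en-1-yl]chromium dichloride (trivalent chromium, formed in the flask) | Cl[Cr](Cl)/C=C(C)\CC1SCCCS1 | intermediate
22 | (1S,2Z)-4-(1,3-dithian-2-yl)-3-methyl-1-[(1R,2R,5R)-2-methyl-5-(propan-2-yl)-6-oxabicyclo[3.1.0]hexan-2-yl]but-2-en-1-ol | O[C@@H](/C=C(C)\CC1SCCCS1)[C@@]2(C)CC[C@]3(C(C)C)O[C@H]23 | intermediate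
23 | tert-butyl{[(1S,2Z)-4-(1,3-dithian-2-yl)-3-methyl-1-[(1R,2S,5R)-2-methyl-5-(propan-2-yl)-6-oxabicyclo[3.1.0]hexan-2-yl]but-2-en-1-yl]oxy}dimethylsilane | CC(C)(C)[Si](C)(C)O[C@@H](/C=C(C)\CC1SCCCS1)[C@@]2(C)CC[C@]3(C(C)C)O[C@H]23 | intermediate
24 | C6-lithio derivative of 23 (2-lithio-1,3-dithiane, formed in the flask) | CC(C)(C)[Si](C)(C)O[C@@H](/C=C(C)\CC1([Li])SCCCS1)[C@@]2(C)CC[C@]3(C(C)C)O[C@H]23 | intermediate
25 | (1S,4R,5S,10S)-10-[(tert-butyldimethylsilyl)oxy]-4-hydroxydauc-8-en-6-one propane-1,3-diyl dithioacetal (cis-fused; 4-OH trans to C6 on ring A) | CC(C)(C)[Si](C)(C)O[C@H]1C=C(C)CC2(SCCCS2)[C@@H]3[C@](O)(C(C)C)CC[C@]13C | intermediate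
26 | (1S,4R,5S,10S)-10-[(tert-butyldimethylsilyl)oxy]-4-hydroxydauc-8-en-6-one | CC(C)(C)[Si](C)(C)O[C@H]1C=C(C)CC(=O)[C@@H]2[C@](O)(C(C)C)CC[C@]12C | intermediate
27 | (1S,4R,5R,6S,10S)-10-[(tert-butyldimethylsilyl)oxy]dauc-8-ene-4,6-diol | CC(C)(C)[Si](C)(C)O[C@H]1C=C(C)C[C@H](O)[C@@H]2[C@](O)(C(C)C)CC[C@]12C | intermediate
28 | (1S,4R,5R,6S,10S)-10-[(tert-butyldimethylsilyl)oxy]-4-hydroxydauc-8-en-6-yl 4-methoxybenzoate | CC(C)(C)[Si](C)(C)O[C@H]1C=C(C)C[C@H](OC(=O)c2ccc(OC)cc2)[C@@H]3[C@](O)(C(C)C)CC[C@]13C | intermediate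
29 | (1S,4R,5R,6S,10S)-4,10-dihydroxydauc-8-en-6-yl 4-methoxybenzoate | O[C@H]1C=C(C)C[C@H](OC(=O)c2ccc(OC)cc2)[C@@H]3[C@](O)(C(C)C)CC[C@]13C | intermediate
30 | (1S,4R,5R,6S,10S)-10-acetoxy-4-hydroxydauc-8-en-6-yl 4-methoxybenzoate (CNP0256979.4) | CC(=O)O[C@H]1C=C(C)C[C@H](OC(=O)c2ccc(OC)cc2)[C@@H]3[C@](O)(C(C)C)CC[C@]13C | target

**Step count**

Total steps: 18. Longest linear sequence: 14 steps (steps 1, 3 to 7 and 11 to 18).

**Steps most likely to fail**

Step 13 (ring B closure). The tertiary dithiane carbanion may fail to reach C5, which is flanked by the quaternary C1 and the fully substituted C4. Base-induced isomerisation of the epoxide to an allylic alcohol, or simple reprotonation, would then take over. The fallback sets out from 13 and 17 and returns at 26; it keeps the C5–C6 disconnection but uses a secondary, less hindered sulfone-stabilised carbanion. Lithiated methyl phenyl sulfone (n-BuLi, THF, −78 °C) would be alkylated with 17 to give {[(3Z)-4-iodo-3-methylbut-3-en-1-yl]sulfonyl}benzene F1. CrCl2/NiCl2 coupling of F1 with 13 would give (1S,2Z)-3-methyl-1-[(1R,2R,5R)-2-methyl-5-(propan-2-yl)-6-oxabicyclo[3.1.0]hexan-2-yl]-5-(phenylsulfonyl)pent-2-en-1-ol F2. Silylation (TBSOTf, 2,6-lutidine) would give its C10 tert-butyldimethylsilyl ether F3. Deprotonation next to sulfur (n-BuLi, THF/HMPA, −78 °C → rt) and the same 7-exo-tet opening at C5 would give (1S,4R,5S,10S)-10-[(tert-butyldimethylsilyl)oxy]-6-(phenylsulfonyl)dauc-8-en-4-ol F4, with C6 uncontrolled. Dianion formation (n-BuLi) and oxidation with bis(trimethylsilyl) peroxide (oxidative desulfonylation) would expel benzenesulfinate and give ketone 26.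

Step 11 (Nozaki–Hiyama–Kishi coupling). Facial selectivity at C10 may be poor in the addition to the α-quaternary aldehyde, since the Felkin–Anh preference between methyl and ring CH2 is small, and the hindered Z alkenylchromium species may add slowly. The fallback sets out from 22, taken as the mixture of C10 epimers, and returns at 22; control is moved from the substrate to a reagent. The mixture would be oxidised with MnO2 (CH2Cl2, rt) to (2Z)-4-(1,3-dithian-2-yl)-3-methyl-1-[(1R,2S,5R)-2-methyl-5-(propan-2-yl)-6-oxabicyclo[3.1.0]hexan-2-yl]but-2-en-1-one F5. F5 would be reduced with BH3·SMe2 and catalytic (R)-2-methyl-CBS-oxazaborolidine (CBS reduction, the quaternary C1 acting as the large group) to give the (10S) alcohol 22.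

Step 14 (dithiane unmasking). The tertiary β-hydroxy ketone may dehydrate or undergo retro-aldol cleavage as it is liberated, and slow hydrolysis at the hindered C6 may allow over-oxidation at sulfur. The fallback sets out from 25 and returns at 27; the C4 hydroxyl is capped before the unmasking. TMSOTf/2,6-lutidine (CH2Cl2, −78 °C) would give (1S,4R,5S,10S)-10-[(tert-butyldimethylsilyl)oxy]-4-[(trimethylsilyl)oxy]dauc-8-en-6-one propane-1,3-diyl dithioacetal F6. PhI(OCOCF3)2 in aqueous MeCN would give (1S,4R,5S,10S)-10-[(tert-butyldimethylsilyl)oxy]-4-[(trimethylsilyl)oxy]dauc-8-en-6-one F7, which can no longer dehydrate or fragment. NaBH4/CeCl3·7H2O (MeOH, −78 °C) would give (1S,4R,5R,6S,10S)-10-[(tert-butyldimethylsilyl)oxy]-4-[(trimethylsilyl)oxy]dauc-8-en-6-ol F8. K2CO3 in MeOH would then remove the trimethylsilyl group selectively and return diol 27.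

**Further compounds**

F1 | step 13 | {[(3Z)-4-iodo-3-methylbut-3-en-1-yl]sulfonyl}benzene | I/C=C(C)\CCS(=O)(=O)c1ccccc1
F2 | step 13 | (1S,2Z)-3-methyl-1-[(1R,2R,5R)-2-methyl-5-(propan-2-yl)-6-oxabicyclo[3.1.0]hexan-2-yl]-5-(phenylsulfonyl)pent-2-en-1-ol | O[C@@H](/C=C(C)\CCS(=O)(=O)c1ccccc1)[C@@]2(C)CC[C@]3(C(C)C)O[C@H]23
F3 | step 13 | C10 tert-butyldimethylsilyl ether of F2 | CC(C)(C)[Si](C)(C)O[C@@H](/C=C(C)\CCS(=O)(=O)c1ccccc1)[C@@]2(C)CC[C@]3(C(C)C)O[C@H]23
F4 | step 13 | (1S,4R,5S,10S)-10-[(tert-butyldimethylsilyl)oxy]-6-(phenylsulfonyl)dauc-8-en-4-ol (C6 uncontrolled) | CC(C)(C)[Si](C)(C)O[C@H]1C=C(C)CC(S(=O)(=O)c2ccccc2)[C@@H]3[C@](O)(C(C)C)CC[C@]13C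
F5 | step 11 | (2Z)-4-(1,3-dithian-2-yl)-3-methyl-1-[(1R,2S,5R)-2-methyl-5-(propan-2-yl)-6-oxabicyclo[3.1.0]hexan-2-yl]but-2-en-1-one | O=C(/C=C(C)\CC1SCCCS1)[C@@]2(C)CC[C@]3(C(C)C)O[C@H]23
F6 | step 14 | (1S,4R,5S,10S)-10-[(tert-butyldimethylsilyl)oxy]-4-[(trimethylsilyl)oxy]dauc-8-en-6-one propane-1,3-diyl dithioacetal | CC(C)(C)[Si](C)(C)O[C@H]1C=C(C)CC2(SCCCS2)[C@@H]3[C@](O[Si](C)(C)C)(C(C)C)CC[C@]13C
F7 | step 14 | (1S,4R,5S,10S)-10-[(tert-butyldimethylsilyl)oxy]-4-[(trimethylsilyl)oxy]dauc-8-en-6-one | CC(C)(C)[Si](C)(C)O[C@H]1C=C(C)CC(=O)[C@@H]2[C@](O[Si](C)(C)C)(C(C)C)CC[C@]12C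
F8 | step 14 | (1S,4R,5R,6S,10S)-10-[(tert-butyldimethylsilyl)oxy]-4-[(trimethylsilyl)oxy]dauc-8-en-6-ol | CC(C)(C)[Si](C)(C)O[C@H]1C=C(C)C[C@H](O)[C@@H]2[C@](O[Si](C)(C)C)(C(C)C)CC[C@]12C
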